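**Retrosynthetic overview**
- The ten-membered ring is released last, not closed: a thermal antarafacial [1,7]-H shift (C19-H to C10) of an (E,Z,E)-cyclodecatriene, which comes from photochemical conrotatory 6π ring opening of the C5–C10 bond of a trans-fused clerodane-type 1,3-diene keto diacid.
- That hexalin diene comes from a Weinreb amide plus 3-furyllithium; its ring A comes from a Diels–Alder reaction of a 2-methyl-1-vinylcyclohexene with methyl propiolate, followed by base-mediated diene conjugation.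
- The vinylcyclohexene comes from an enol triflate (Stille), made after α-methylation of a keto ester; both permanent stereocentres (C8, C9) are set in the first step by Cu-catalysed asymmetric conjugate vinylation and enolate alkylation of 2-methylcyclohexenone.
- Ring order: ring B (bought) → ring A (Diels–Alder) → ten-membered ring (opening of the A/B fusion bond, then H shift). The two ring-fusion stereocentres are temporary.

Assumption: locants C1–C20 are clerodane-type locants of the target (ring C1–C10; C5 carries the =CH2 (C19), C8 is CH–CO2H (C17), C9 is the quaternary carbon with CH3 (C20) and C11H2–C12(=O)–furyl, C4 carries C18O2H); the chiral copper ligand is used as the antipode that gives the stated configuration.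

**Step 1**
Reactants: 1 2-methylcyclohex-2-en-1-one; 2 vinylmagnesium bromide; 3 2-bromo-N-methoxy-N-methylacetamide
Product: 5 2-[(1S,6S)-6-ethenyl-1-methyl-2-oxocyclohexyl]-N-methoxy-N-methylacetamide, via magnesium enolate 4 (not isolated)
Conditions: 2 (1.2 equiv), Cu(OTf)2 (3 mol %), chiral imidazolinium NHC precursor (4 mol %), Et2O, −30 °C; then 3, DMPU, THF, −30 → 0 °C
Reagents that add atoms: none
Why: Cu–NHC-catalysed asymmetric conjugate addition of the Grignard reagent sets C8 under ligand control, and the magnesium enolate is then alkylated anti to the new vinyl group (tandem Michael addition/enolate alkylation), so the quaternary C9 forms with CH2C(O)N trans and CH3 cis to vinyl.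

**Step 2**
Reactants: 5
Product: 6 methyl (1R,2S)-2-{2-[methoxy(methyl)amino]-2-oxoethyl}-2-methyl-3-oxocyclohexane-1-carboxylate
Conditions: O3, 2.5 M NaOH/MeOH, CH2Cl2, −78 °C
Reagents that add atoms: ozone O=[O+][O-]; methanol CO
Why: Marshall ozonolysis in methanolic NaOH turns the terminal alkene directly into the methyl ester (methoxy hydroperoxide dehydration) at −78 °C, leaving ketone, Weinreb amide and both stereocentres untouched.

**Step 3**
Reactants: 6
Product: 8 methyl (1R,2S,4RS)-2-{2-[methoxy(methyl)amino]-2-oxoethyl}-2,4-dimethyl-3-oxocyclohexane-1-carboxylate, via lithium enolate 7 (not isolated)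
Conditions: LDA (1.05 equiv), THF, −78 °C; MeI, −78 → −40 °C
Reagents that add atoms: iodomethane CI
Why: Kinetic enolate alkylation; the ketone can enolise only away from the quaternary C9 and is more acidic than the ester and amide, and the epimer mixture at the new methyl-bearing carbon (ring locant 4 of 8, C5 in target numbering) is irrelevant because that carbon becomes sp2 in step 4.

**Step 4**
Reactants: 8
Product: 10 methyl (1R,2S)-2-{2-[methoxy(methyl)amino]-2-oxoethyl}-2,4-dimethyl-3-(trifluoromethylsulfonyloxy)cyclohex-3-ene-1-carboxylate, via potassium enolate 9 (not isolated)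
Conditions: KHMDS, THF, −78 °C; PhNTf2, −78 → 0 °C; aq. NH4Cl
Reagents that add atoms: N-phenylbis(trifluoromethanesulfonimide) O=S(=O)(N(c1ccccc1)S(=O)(=O)C(F)(F)F)C(F)(F)F
Why: Enol triflate formation through the only possible (tetrasubstituted) enolate, as for 2,2,6-trisubstituted cyclohexanones; no stereocentre is affected.

**Step 5**
Reactants: 10; 11 tributyl(vinyl)stannane
Product: 12 methyl (1R,2S)-3-ethenyl-2-{2-[methoxy(methyl)amino]-2-oxoethyl}-2,4-dimethylcyclohex-3-ene-1-carboxylate
Conditions: Pd(PPh3)4 (5 mol %), LiCl (3 equiv), THF, 70 °C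
Reagents that add atoms: none
Why: Stille coupling of a hindered cyclohexenyl triflate with a vinylstannane is the standard entry to 2-methyl-1-vinylcyclohexene dienes and tolerates the ester and the Weinreb amide.

**Step 6**
Reactants: 12; 13 methyl propiolate
Product: 15 dimethyl (4aR,5R,6R,8aR)-5-{2-[methoxy(methyl)amino]-2-oxoethyl}-5,8a-dimethyl-4a,5,6,7,8,8a-hexahydronaphthalene-1,6-dicarboxylate, via 1,4-diene cycloadduct 14 (not isolated)
Conditions: 13 (4 equiv), BHT, PhMe, 120 °C, sealed tube; evaporate; DBU, PhMe, 80 °C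
Reagents that add atoms: none
Why: Thermal Diels–Alder reaction of the vinylcyclohexene with the alkynoate (as in drimane syntheses) joins the CH2 terminus to the alkyne β-carbon ("ortho" regiochemistry) and adds to C5 anti to the pseudo-axial C20 methyl, and DBU then conjugates the skipped diene through the extended enolate, which is protonated at C10 away from both axial methyls to give the trans ring fusion (both new centres are temporary).

**Step 7**
Reactants: 15
Product: 17 (4aR,5R,6R,8aR)-5-{2-[methoxy(methyl)amino]-2-oxoethyl}-5,8a-dimethyl-4a,5,6,7,8,8a-hexahydronaphthalene-1,6-dicarboxylic acid, via disodium dicarboxylate 16 (not isolated)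
Conditions: 2 M aq. NaOH (6 equiv), THF/MeOH, 45 °C; 1 M HCl to pH 3, extract, dry azeotropically (PhMe)
Reagents that add atoms: sodium hydroxide [Na+].[OH-]
Why: Saponification (BAc2) of the two methyl esters is faster than hydrolysis of the Weinreb amide, and any base equilibration at C10 or C8 returns the more stable trans-fused, equatorial-carboxyl isomer; the free diacid is isolated and dried so that the next step starts from a water- and hydroxide-free substrate.

**Step 8**
Reactants: 17; 18 3-bromofuran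
Product: 21 (4aR,5R,6R,8aR)-5-[2-(furan-3-yl)-2-oxoethyl]-5,8a-dimethyl-4a,5,6,7,8,8a-hexahydronaphthalene-1,6-dicarboxylic acid, via dilithium dicarboxylate 19 (not isolated), via trilithium tetrahedral adduct 20 (not isolated)
Conditions: 18, n-BuLi, THF, −78 °C; add 17 in THF (3.3 equiv ArLi per 17), −78 °C; aq. HCl to pH 3
Reagents that add atoms: 3-furyllithium [Li]c1ccoc1 (made in the flask from 18 and n-BuLi)
Why: Weinreb ketone synthesis; the first two equivalents of aryllithium convert the acids into unreactive lithium carboxylates, the third adds once to the amide to give a chelated adduct that collapses to the ketone only on work-up, and −78 °C prevents 3-furyl to 2-furyl lithium isomerisation.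

**Step 9**
Reactants: 21
Product: 23 (1R,2S,4Z,6E)-2-[2-(furan-3-yl)-2-oxoethyl]-2-methyl-8-methylidenecyclodeca-4,6-diene-1,7-dicarboxylic acid, via E,Z,E-cyclodecatriene 22 (not isolated)
Conditions: hν (300 nm), degassed THF, −40 °C, to about 50 % conversion; then dark, 40 °C; recycle recovered 21
Reagents that add atoms: none
Why: Irradiation of the trans-fused cyclohexa-1,3-diene causes conrotatory 6π-electrocyclic opening of the C5–C10 bond to the helical (E,Z,E)-triene (previtamin D analogy; the dienoic acid should absorb far more strongly at 300 nm than the furyl ketone), whose locked cZc geometry holds a C19 hydrogen over C10 for the thermal antarafacial [1,7]-sigmatropic hydrogen shift that gives the 5(19)-methylene and the two ring-cis double bonds, with C8 and C9 untouched.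

**Compound list**
1 | 2-methylcyclohex-2-en-1-one | CC1=CCCCC1=O | starting material
2 | vinylmagnesium bromide | C=C[Mg]Br | starting material
3 | 2-bromo-N-methoxy-N-methylacetamide | CON(C)C(=O)CBr | starting material
4 | bromomagnesium (3S)-3-ethenyl-2-methylcyclohex-1-en-1-olate | CC1=C(O[Mg]Br)CCC[C@H]1C=C | intermediate
5 | 2-[(1S,6S)-6-ethenyl-1-methyl-2-oxocyclohexyl]-N-methoxy-N-methylacetamide | O=C1CCC[C@@H](C=C)[C@]1(C)CC(=O)N(C)OC | intermediate
6 | methyl (1R,2S)-2-{2-[methoxy(methyl)amino]-2-oxoethyl}-2-methyl-3-oxocyclohexane-1-carboxylate | O=C1CCC[C@@H](C(=O)OC)[C@]1(C)CC(=O)N(C)OC | intermediate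
7 | lithium (5R,6S)-5-(methoxycarbonyl)-6-{2-[methoxy(methyl)amino]-2-oxoethyl}-6-methylcyclohex-1-en-1-olate | [Li]OC1=CCC[C@@H](C(=O)OC)[C@]1(C)CC(=O)N(C)OC | intermediate
8 | methyl (1R,2S,4RS)-2-{2-[methoxy(methyl)amino]-2-oxoethyl}-2,4-dimethyl-3-oxocyclohexane-1-carboxylate | CC1CC[C@@H](C(=O)OC)[C@](C)(CC(=O)N(C)OC)C1=O | intermediate
9 | potassium (5R,6S)-5-(methoxycarbonyl)-6-{2-[methoxy(methyl)amino]-2-oxoethyl}-2,6-dimethylcyclohex-1-en-1-olate | [K]OC1=C(C)CC[C@@H](C(=O)OC)[C@]1(C)CC(=O)N(C)OC | intermediate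
10 | methyl (1R,2S)-2-{2-[methoxy(methyl)amino]-2-oxoethyl}-2,4-dimethyl-3-(trifluoromethylsulfonyloxy)cyclohex-3-ene-1-carboxylate | CC1=C(OS(=O)(=O)C(F)(F)F)[C@@](C)(CC(=O)N(C)OC)[C@H](C(=O)OC)CC1 | intermediate
11 | tributyl(vinyl)stannane | C=C[Sn](CCCC)(CCCC)CCCC | starting material
12 | methyl (1R,2S)-3-ethenyl-2-{2-[methoxy(methyl)amino]-2-oxoethyl}-2,4-dimethylcyclohex-3-ene-1-carboxylate | C=CC1=C(C)CC[C@@H](C(=O)OC)[C@]1(C)CC(=O)N(C)OC | intermediate
13 | methyl propiolate | C#CC(=O)OC | starting material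
14 | dimethyl (5S,6R,8aR)-5-{2-[methoxy(methyl)amino]-2-oxoethyl}-5,8a-dimethyl-3,5,6,7,8,8a-hexahydronaphthalene-1,6-dicarboxylate | C[C@@]12CC[C@@H](C(=O)OC)[C@](C)(CC(=O)N(C)OC)C1=CCC=C2C(=O)OC | intermediate
15 | dimethyl (4aR,5R,6R,8aR)-5-{2-[methoxy(methyl)amino]-2-oxoethyl}-5,8a-dimethyl-4a,5,6,7,8,8a-hexahydronaphthalene-1,6-dicarboxylate | C[C@@]12CC[C@@H](C(=O)OC)[C@](C)(CC(=O)N(C)OC)[C@H]1C=CC=C2C(=O)OC | intermediate
16 | disodium (4aR,5R,6R,8aR)-5-{2-[methoxy(methyl)amino]-2-oxoethyl}-5,8a-dimethyl-4a,5,6,7,8,8a-hexahydronaphthalene-1,6-dicarboxylate | [Na+].[Na+].C[C@@]12CC[C@@H](C(=O)[O-])[C@](C)(CC(=O)N(C)OC)[C@H]1C=CC=C2C(=O)[O-] | intermediate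
17 | (4aR,5R,6R,8aR)-5-{2-[methoxy(methyl)amino]-2-oxoethyl}-5,8a-dimethyl-4a,5,6,7,8,8a-hexahydronaphthalene-1,6-dicarboxylic acid | C[C@@]12CC[C@@H](C(=O)O)[C@](C)(CC(=O)N(C)OC)[C@H]1C=CC=C2C(=O)O | intermediate
18 | 3-bromofuran | Brc1ccoc1 | starting material
19 | dilithium (4aR,5R,6R,8aR)-5-{2-[methoxy(methyl)amino]-2-oxoethyl}-5,8a-dimethyl-4a,5,6,7,8,8a-hexahydronaphthalene-1,6-dicarboxylate | [Li+].[Li+].C[C@@]12CC[C@@H](C(=O)[O-])[C@](C)(CC(=O)N(C)OC)[C@H]1C=CC=C2C(=O)[O-] | intermediate
20 | trilithium tetrahedral adduct of 19 with 3-furyllithium (carbinol carbon unassigned) | [Li+].[Li+].[Li+].C[C@@]12CC[C@@H](C(=O)[O-])[C@](C)(CC([O-])(N(C)OC)c3ccoc3)[C@H]1C=CC=C2C(=O)[O-] | intermediate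
21 | (4aR,5R,6R,8aR)-5-[2-(furan-3-yl)-2-oxoethyl]-5,8a-dimethyl-4a,5,6,7,8,8a-hexahydronaphthalene-1,6-dicarboxylic acid | C[C@@]12CC[C@@H](C(=O)O)[C@](C)(CC(=O)c3ccoc3)[C@H]1C=CC=C2C(=O)O | intermediate
22 | (1R,2R,3E,5Z,7Z)-2-[2-(furan-3-yl)-2-oxoethyl]-2,8-dimethylcyclodeca-3,5,7-triene-1,7-dicarboxylic acid (ring geometry E,Z,E; C19 methyl cis to C3) | C/C1=C(C(=O)O)\C=C/C=C/[C@@](C)(CC(=O)c2ccoc2)[C@H](C(=O)O)CC1 | intermediate
23 | (1R,2S,4Z,6E)-2-[2-(furan-3-yl)-2-oxoethyl]-2-methyl-8-methylidenecyclodeca-4,6-diene-1,7-dicarboxylic acid | C=C1CC[C@@H](C(=O)O)[C@](C)(CC(=O)c2ccoc2)C/C=C\C=C/1C(=O)O | target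

**Totals**
Total step count: 9. Longest linear sequence: 9 steps (1 → 23).

**Three steps most likely to fail**

Step 9 (photochemical opening and [1,7]-H shift). Risks: the (E,Z,E)-triene 22 can re-close thermally (disrotatory) to a cis-fused diene instead of shifting hydrogen; over-irradiation of 22 or 23; energy transfer or hydrogen abstraction by the furyl ketone. Fallback: set out from 17 and run the cascade before the ketone exists. Irradiation of 17 (300 nm, −40 °C) gives the E,Z,E-triene Weinreb diacid (1R,2R,3E,5Z,7Z)-2-{2-[methoxy(methyl)amino]-2-oxoethyl}-2,8-dimethylcyclodeca-3,5,7-triene-1,7-dicarboxylic acid F6. Warming in the dark converts it into the seco-triene Weinreb diacid (1R,2S,4Z,6E)-2-{2-[methoxy(methyl)amino]-2-oxoethyl}-2-methyl-8-methylidenecyclodeca-4,6-diene-1,7-dicarboxylic acid F7. Treatment with 3-furyllithium (from 18 and n-BuLi) as in step 8, through the dilithium dicarboxylate of F7 F8 and the trilithium tetrahedral adduct of F8 with 3-furyllithium F9, then arrives at 23.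

Step 6 (Diels–Alder and conjugation). Risks: the diene is hindered (quaternary C9 next to the diene, a new quaternary C5); regiochemistry; wrong ring fusion. Fallback: set out from 10 and form ring A by electrocyclisation instead. Sonogashira coupling of 10 with methyl (E)-pent-2-en-4-ynoate (Pd(PPh3)2Cl2, CuI, Et3N) gives the dienyne methyl (1R,2S)-3-[(3E)-5-methoxy-5-oxopent-3-en-1-yn-1-yl]-2-{2-[methoxy(methyl)amino]-2-oxoethyl}-2,4-dimethylcyclohex-3-ene-1-carboxylate F3. Semi-reduction with Zn(Cu/Ag) gives the trienoate methyl (1R,2S)-3-[(1Z,3E)-5-methoxy-5-oxopenta-1,3-dien-1-yl]-2-{2-[methoxy(methyl)amino]-2-oxoethyl}-2,4-dimethylcyclohex-3-ene-1-carboxylate F4. Heating in toluene (110–130 °C) closes the C4–C5 bond by thermal disrotatory 6π-electrocyclisation to the cyclohexadiene dimethyl (1S,5S,6R,8aS)-5-{2-[methoxy(methyl)amino]-2-oxoethyl}-5,8a-dimethyl-1,5,6,7,8,8a-hexahydronaphthalene-1,6-dicarboxylate F5. DBU then deprotonates C4 and reprotonates C10 (equilibrating any cis-fused diene from a thermal [1,5]-H shift) to come back to the route at 15.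

Step 1 (asymmetric vinylation and alkylation). Risks: modest enantioselectivity of a vinyl Grignard on an α-substituted enone; sluggish alkylation of the hindered magnesium enolate; proton transfer from 3. Fallback: set out from 1 and 2 and separate the two events. The same copper-catalysed addition run with TMSCl gives the isolable silyl enol ether trimethyl{[(3S)-3-ethenyl-2-methylcyclohex-1-en-1-yl]oxy}silane F1, on which the enantiomeric excess can be checked. MeLi in THF converts it into the regiodefined lithium enolate lithium (3S)-3-ethenyl-2-methylcyclohex-1-en-1-olate F2, which is alkylated with 3 in THF/HMPA to come back to the route at 5.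

**Further compounds**
F1 | step 1 | trimethyl{[(3S)-3-ethenyl-2-methylcyclohex-1-en-1-yl]oxy}silane | CC1=C(O[Si](C)(C)C)CCC[C@H]1C=C
F2 | step 1 | lithium (3S)-3-ethenyl-2-methylcyclohex-1-en-1-olate | CC1=C(O[Li])CCC[C@H]1C=C
F3 | step 6 | methyl (1R,2S)-3-[(3E)-5-methoxy-5-oxopent-3-en-1-yn-1-yl]-2-{2-[methoxy(methyl)amino]-2-oxoethyl}-2,4-dimethylcyclohex-3-ene-1-carboxylate | COC(=O)/C=C/C#CC1=C(C)CC[C@@H](C(=O)OC)[C@]1(C)CC(=O)N(C)OC
F4 | step 6 | methyl (1R,2S)-3-[(1Z,3E)-5-methoxy-5-oxopenta-1,3-dien-1-yl]-2-{2-[methoxy(methyl)amino]-2-oxoethyl}-2,4-dimethylcyclohex-3-ene-1-carboxylate | COC(=O)/C=C/C=C\C1=C(C)CC[C@@H](C(=O)OC)[C@]1(C)CC(=O)N(C)OC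
F5 | step 6 | dimethyl (1S,5S,6R,8aS)-5-{2-[methoxy(methyl)amino]-2-oxoethyl}-5,8a-dimethyl-1,5,6,7,8,8a-hexahydronaphthalene-1,6-dicarboxylate | C[C@@]12CC[C@@H](C(=O)OC)[C@](C)(CC(=O)N(C)OC)C1=CC=C[C@@H]2C(=O)OC
F6 | step 9 | (1R,2R,3E,5Z,7Z)-2-{2-[methoxy(methyl)amino]-2-oxoethyl}-2,8-dimethylcyclodeca-3,5,7-triene-1,7-dicarboxylic acid | C/C1=C(C(=O)O)\C=C/C=C/[C@@](C)(CC(=O)N(C)OC)[C@H](C(=O)O)CC1
F7 | step 9 | (1R,2S,4Z,6E)-2-{2-[methoxy(methyl)amino]-2-oxoethyl}-2-methyl-8-methylidenecyclodeca-4,6-diene-1,7-dicarboxylic acid | C=C1CC[C@@H](C(=O)O)[C@](C)(CC(=O)N(C)OC)C/C=C\C=C/1C(=O)O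
F8 | step 9 | dilithium dicarboxylate of F7 | [Li+].[Li+].C=C1CC[C@@H](C(=O)[O-])[C@](C)(CC(=O)N(C)OC)C/C=C\C=C/1C(=O)[O-]
F9 | step 9 | trilithium tetrahedral adduct of F8 with 3-furyllithium | [Li+].[Li+].[Li+].C=C1CC[C@@H](C(=O)[O-])[C@](C)(CC([O-])(N(C)OC)c2ccoc2)C/C=C\C=C/1C(=O)[O-]
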